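## Retrosynthetic overview
1. Target **11** is the (2S)-flavanone. It comes from tris-TBS ether **10** by a buffered global desilylation, with no acid and no free base.
2. The key disconnection is the C2–C1' bond, not the chalcone aldol/oxa-Michael pair. A Rh(I)/chiral bisphosphine asymmetric 1,4-addition of chromenylboronic acid **7** to the intact chromone **9** joins the fragments and sets the only stereocentre in one step.
3. **7** comes from bromochromene **6** by Li–Br exchange and borylation. The dimethylpyran ring comes from 5-bromo-2,3-dihydroxybenzaldehyde **2** and 2-methylpropenyl Grignard **3**, through an o-quinone methide oxa-6π closure.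
4. Ring order: the A/C benzopyranone is bought intact (**8**), and the pyran on ring B is closed in step 3. No ring is formed after the coupling; C2 of ring C only goes from sp2 to sp3.

Assumptions (one line each):
- The stereocentre decodes as 2S (O1 > C1' > C3 > H), the natural flavanone series.
- **1**, **3** and **8** (CAS 31721-94-5) are taken as catalogue chemicals.
- The ligand sense in step 7 follows the (S)-biaryl bisphosphine → (S)-3-arylcyclohexanone model and is to be confirmed on **10** by chiral HPLC/ECD.

## Route

**Step 1**
Reactants: **1**, 5-bromo-2-hydroxy-3-methoxybenzaldehyde (5-bromo-o-vanillin)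
Product: **2**, 5-bromo-2,3-dihydroxybenzaldehyde
Conditions: BBr3 (2.2 equiv), CH2Cl2, −78 °C → rt; H2O quench
Reagents that add atoms: none
Why: BBr3 aryl methyl ether cleavage is routine on o-vanillins and leaves the aldehyde and the ArBr intact; it is done first because the later chromene would not survive BBr3.

**Step 2**
Reactants: **2**; **3**, 2-methyl-1-propenylmagnesium bromide (3.5 equiv, 0.5 M in THF)
Product: **4**, (±)-1-(5-bromo-2,3-dihydroxyphenyl)-3-methylbut-2-en-1-ol (racemic, carried on crude)
Conditions: THF, 0 °C → rt, Ar; sat. aq NH4Cl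
Reagents that add atoms: 2-methyl-1-propenylmagnesium bromide (= **3**), CC(C)=C[Mg]Br
Why: Grignard 1,2-addition, in which two equivalents deprotonate the phenols and the third adds to the chelated aldehyde while the ArBr is inert to a vinyl Grignard at this temperature; the carbinol stereocentre is erased in step 3.

**Step 3**
Reactants: **4**
Product: **5**, 6-bromo-2,2-dimethyl-2H-chromen-8-ol
Conditions: PPTS (5 mol %), 4 Å MS, toluene, 80 °C
Reagents that add atoms: none
Why: The benzylic and allylic carbinol loses water to give a vinyl o-quinone methide that closes by oxa-6π electrocyclisation; only the 2-OH is ortho to the carbinol, so one regioisomer forms (Br para to the ring O, free OH at C8).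

**Step 4**
Reactants: **5**
Product: **6**, [(6-bromo-2,2-dimethyl-2H-chromen-8-yl)oxy](tert-butyl)dimethylsilane
Conditions: TBSCl (1.2 equiv), imidazole (2.5 equiv), DMF, rt
Reagents that add atoms: TBSCl, CC(C)(C)[Si](C)(C)Cl
Why: This is a standard phenol silylation; the aryl TBS ether tolerates n-BuLi at −78 °C and wet Rh catalysis, and it comes off later without acid, which protects the chromene.

**Step 5**
Reactants: **6**
Product: **7**, {8-[(tert-butyldimethylsilyl)oxy]-2,2-dimethyl-2H-chromen-6-yl}boronic acid
Conditions: B(OiPr)3 (1.5 equiv), THF, −78 °C, then n-BuLi (1.1 equiv, in-situ quench), → 0 °C; aq NH4Cl/0.5 M HCl (10 min)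
Reagents that add atoms: triisopropyl borate, CC(C)OB(OC(C)C)OC(C)C; water, O
Why: Li–Br exchange followed by borate trapping, which is far faster at −78 °C than attack on Si or on the alkene; the aryllithium is meta to OTBS, so no retro-Brook shift occurs, and brief dilute acid hydrolyses only the borate.

**Step 6**
Reactants: **8**, 5,7-dihydroxy-4H-chromen-4-one
Product: **9**, 5,7-bis[(tert-butyldimethylsilyl)oxy]-4H-chromen-4-one
Conditions: TBSOTf (2.6 equiv), 2,6-lutidine (4 equiv), CH2Cl2, 0 °C → rt; aq NaHCO3; Et3N-deactivated SiO2
Reagents that add atoms: TBSOTf, CC(C)(C)[Si](C)(C)OS(=O)(=O)C(F)(F)F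
Why: The silyl triflate is strong enough to cap the hydrogen-bonded 5-OH, and any reversible 4-silyloxybenzopyrylium reverts to chromone on quench; capping 5-OH stops it forming an acac-like chelate with C4=O that would deactivate Rh in step 7.

**Step 7 (key step)**
Reactants: **9** (1.0 equiv); **7** (1.8 equiv, added in two portions)
Product: **10**, (2S)-5,7-bis[(tert-butyldimethylsilyl)oxy]-2-{8-[(tert-butyldimethylsilyl)oxy]-2,2-dimethyl-2H-chromen-6-yl}-2,3-dihydro-4H-chromen-4-one
Conditions: [RhCl(C2H4)2]2 (1.5 mol %), (S)-MeO-F12-BIPHEP [(S)-2,2'-bis{bis(3,4,5-trifluorophenyl)phosphino}-6,6'-dimethoxybiphenyl, 3.3 mol %], aq KOH (6 mol %), degassed toluene/H2O 10:1, 25–35 °C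
Reagents that add atoms: none (water supplies only the C3 hydrogen)
Why: In this Hayashi–Miyaura asymmetric 1,4-addition the Ar–Rh(I) species inserts the chromone C2=C3 bond on the face left open by the (S)-biaryl bisphosphine, the same quadrant model that gives (S)-3-arylcyclohexanones and maps to 2S here because O1 replaces C4; the π-acidic ligand offsets the low electrophilicity of the 5,7-dioxygenated chromone, fast protonolysis of the oxa-π-allyl-Rh in wet toluene at ≤35 °C outruns β-aryloxide elimination and 1,2-addition, and the hindered, unactivated chromene alkene is not an acceptor.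

**Step 8**
Reactants: **10**
Product: **11**, (2S)-5,7-dihydroxy-2-(8-hydroxy-2,2-dimethyl-2H-chromen-6-yl)-2,3-dihydro-4H-chromen-4-one (target)
Conditions: TBAF (3.5 equiv)/AcOH (4.5 equiv), THF, 0 °C, 1 h; pH 5–6 buffer work-up
Reagents that add atoms: none
Why: Fluoride cleaves all three aryl silyl ethers while the acetic acid buffer prevents phenoxide-driven retro-oxa-Michael opening, so C2 is retained; the 4'-oxygen is an alkyl ether, which rules out p-quinone-methide racemisation, and the acid-sensitive chromene never meets strong acid.

## Compound list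
1 | 5-bromo-2-hydroxy-3-methoxybenzaldehyde | COc1cc(Br)cc(C=O)c1O | starting material
2 | 5-bromo-2,3-dihydroxybenzaldehyde | O=Cc1cc(Br)cc(O)c1O | intermediate
3 | 2-methyl-1-propenylmagnesium bromide | CC(C)=C[Mg]Br | starting material
4 | (±)-1-(5-bromo-2,3-dihydroxyphenyl)-3-methylbut-2-en-1-ol | CC(C)=CC(O)c1cc(Br)cc(O)c1O | intermediate
5 | 6-bromo-2,2-dimethyl-2H-chromen-8-ol | CC1(C)C=Cc2cc(Br)cc(O)c2O1 | intermediate
6 | 6-bromo-8-(TBS-oxy)-2,2-dimethyl-2H-chromene | CC1(C)C=Cc2cc(Br)cc(O[Si](C)(C)C(C)(C)C)c2O1 | intermediate
7 | [8-(TBS-oxy)-2,2-dimethyl-2H-chromen-6-yl]boronic acid | CC1(C)C=Cc2cc(B(O)O)cc(O[Si](C)(C)C(C)(C)C)c2O1 | intermediate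
8 | 5,7-dihydroxy-4H-chromen-4-one | O=c1ccoc2cc(O)cc(O)c12 | starting material
9 | 5,7-bis(TBS-oxy)-4H-chromen-4-one | O=c1ccoc2cc(O[Si](C)(C)C(C)(C)C)cc(O[Si](C)(C)C(C)(C)C)c12 | intermediate
10 | (2S)-tris-TBS flavanone | CC1(C)C=Cc2cc([C@@H]3CC(=O)c4c(O[Si](C)(C)C(C)(C)C)cc(O[Si](C)(C)C(C)(C)C)cc4O3)cc(O[Si](C)(C)C(C)(C)C)c2O1 | intermediate
11 | (2S)-5,7-dihydroxy-2-(8-hydroxy-2,2-dimethyl-2H-chromen-6-yl)chroman-4-one | CC1(C)C=Cc2cc([C@@H]3CC(=O)c4c(O)cc(O)cc4O3)cc(O)c2O1 | target

## Summary
Total steps: 8. Steps 2 and 3 are telescoped without purification.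
Longest linear sequence: 7 (steps 1–5, 7, 8). Step 6 is the one-step convergent branch.

Three steps most likely to fail:
1. **Step 7.** The electron-rich chromone may be too poor an acceptor, **7** may protodeboronate, or ee may erode through ring opening.
   - Fallback: set C2 by C–H rather than C–C bond formation.
   - Join **7** and **9** to the achiral flavone by Pd(II)/O2 oxidative arylation (conjugate addition followed by β-H elimination).
   - Then run an asymmetric CuH/chiral bisphosphine/silane 1,4-reduction. The nucleophilic hydride should select the polarised enone over the hindered chromene alkene.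
2. **Step 2.** The magnesium bis-phenoxide of **2** may be insoluble or too unreactive, and the free catechol may oxidise.
   - Fallback: build the pyran by an aromatic propargyl Claisen sequence instead.
   - O-alkylate 4-bromo-2-methoxyphenol with 3-chloro-3-methylbut-1-yne (Cu catalysis, DBU).
   - A thermal [3,3]/[1,5]-H/oxa-6π cascade gives 6-bromo-8-methoxy-2,2-dimethylchromene.
   - NaSEt demethylation then gives **5**.
3. **Step 6.** Silylation of the 5-OH may be incomplete, or the peri 5-OTBS may hydrolyse in step 7, and the freed 5-OH would then chelate Rh.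
   - Fallback: change the protecting-group logic to MOM ethers on all three phenols (NaH/MOMCl on **8**, DIPEA/MOMCl on **5**). These are inert to aqueous Rh conditions.
   - Finish with a mild heterogeneous or thiol-assisted MOM cleavage (NaHSO4·SiO2, or ZnBr2/n-PrSH) in place of fluoride.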